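A one-step world, with substrate turning first-order into target, gives every charge the same percentage at a given time, so it offers no order, and I read Sunday's run for a second path.

| flask | substrate | remark | time |
|---|---|---|---|
| Sunday's | 0.15 M | run made earlier |  |
| green | 1.0 M |  | 4.0 min |
| blue | 0.50 M |  | 4.0 min |
| amber | 2.0 M |  | 4.0 min |
| teal | 0.12 M |  | 4.0 min |
| grey | 1.5 M |  | 4.0 min |

Sunday's run (percent of the substrate charged)

| time / min | target / % | substrate / % |
|---|---|---|
| 0.500 | 11.4 | 33.6 |
| 1.00 | 21.1 | 28.1 |
| 1.33 | 27.2 | 25.3 |
| 2.00 | 36.1 | 21.2 |
| 2.50 | 41.2 | 18.1 |
| 3.00 | 45.2 | 16.5 |

(standard deviation of a reading: 0.3 percentage points)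



1. all flasks from highest to lowest amount of target, in percent of the substrate charged, at 4.0 min (green / blue / amber / teal / grey)
2. the amount of target, in percent of the substrate charged of the flask you put first, at 4.0 min
3. the amount of target, in percent of the substrate charged of the flask you put last, at 4.0 min

In Sunday's run the fastest rung was over before the first reading at 0.500 min: substrate stood at 33.6% with target at 11.4%, which I took for a quick balance with an unseen partner holding 1.64 parts per part of substrate. On the next rung substrate and partner, together the pool, drained at 0.284 min⁻¹, a half-life of 2.44 min. Alongside it ran a second loss: at 3.00 min target and pool left 11.3% of the charge unaccounted for, which against target gives 0.250, and this leak per share of target is the leak ratio, a selectivity factor turned upside down. It read 0.228 at 1.00 min and 0.222 at 2.00 min, so I held it steady through a run.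

My reckoned end state followed: target took one part in one plus the ratio of whatever was spent, and I let a flask approach this at the drain to target, 0.228 min⁻¹, times one plus the ratio. Sunday's single charge can't show how the ratio moves with charge, but a one-body leak returns the flat world, so I committed to a two-body leak, with the ratio proportional to charge and the drain to target unchanged. Teal then had ratio 0.200 and reached 55.4%; amber had 3.33 and reached 22.6%, and my order ran by rising charge: teal, blue, green, grey, amber.

The forecast, which differs from my reckoning, gave blue > teal > green > grey > amber, with 36.4% first and 9.15% last, reading the burst as “a fixed amount of some reagent”.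

The flasks gave teal > blue > green > grey > amber, with teal at 51.8% and amber at 24.3%.

    substrate ⇌ intermediate (K = 1.60, k = 0.120 s⁻¹)
    intermediate ⇌ target (K = 5.20, k = 0.00810 s⁻¹)
    substrate ⇌ dormant form (K = 1.30, k = 0.00150 s⁻¹)
    substrate + target → side product (k = 0.0130 M⁻¹ s⁻¹)
    2 substrate → homo dimer (k = 0.00710 M⁻¹ s⁻¹)

In teal, substrate and intermediate relaxed by their own step alone with a half-life of 0.0592 min, shorter than the 1.20 min of intermediate and target by theirs, and that second time was short against 4.0 min. In amber, at 2.00 min, homo dimer held 25.8% and side product 15.9% beside target at 21.6%. Counting dormant form, side product and homo dimer as the leak, the ratio at 4.00 min stood at 0.288 in teal and 2.51 in amber. For a neighbour like teal but charged at 0.30 M, my rule gave ratio 0.500 and target 49.7%; at 4.00 min that flask stood at ratio 0.512 and target 46.6%.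

The data were generated by integration with made-up constants, noise included.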